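**Retrosynthetic overview**

1. Asterelin A (21) comes from its di-O-methyl ether 20, and 20 from bromophenol 19 by closing the 18-membered ring at the ring D–O–ring C diaryl ether bond (Ullmann etherification).
2. 19 comes from dibenzofuran aldehyde 14 and benzylphosphonate 16, which build the C7 ethano bridge to ring C (Horner–Wadsworth–Emmons olefination, diimide reduction, debenzylation).
3. The furan ring is opened at O–C4a. On ring A the oxygen-bearing C4a is separated from the C3 oxygen by the single CH at C4, so a chlorine at C4 (one ortho hydrogen only, at C4a) gives a C4≡C4a aryne flanked by C3–OMe, which takes the ring B phenoxide (O on C5a) at C4a.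
4. The aryne precursor 10 comes from boronate 7 and bromophenol acetal 9 (Suzuki coupling, C9a–C9b bond); 7 comes from aldehyde 1 by bromination para to OMe, olefination with phosphonate 4, diimide reduction and borylation.
5. Ring order: the four benzene rings A–D are bought; the furan ring is formed in step 8 and the macrocycle in step 14.

Key step: step 8

Remark: dibenzofuran numbering of the target is used throughout (ring A = C1–C4, C4a, C9b; ring B = C5a–C9a; ring C = the 3-aryloxy-4-hydroxyphenyl ring; ring D = the para-phenylene ring). The target is treated as achiral, as its SMILES carries no stereodescriptor. 3-Bromo-4-methoxybenzyl bromide and LiTMP solution are taken as purchased.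

**Route**

Step 1
Reactants: 1 4-chloro-3-methoxybenzaldehyde
Product: 2 2-bromo-4-chloro-5-methoxybenzaldehyde
Conditions: Br2, AcOH, rt
Reagents that add atoms: bromine, BrBr
Why: Electrophilic aromatic bromination should go para to the methoxy group (ortho to CHO), since the only other methoxy-activated site lies between OMe and CHO, as in the bromination of 3-methoxybenzaldehyde.

Step 2
Reactants: 3 4-benzyloxybenzyl chloride
Product: 4 diethyl (4-benzyloxybenzyl)phosphonate
Conditions: P(OEt)3 (neat), 150 °C
Reagents that add atoms: triethyl phosphite, CCOP(OCC)OCC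
Why: Michaelis–Arbuzov reaction of a reactive benzylic chloride with triethyl phosphite, driven by loss of chloroethane.

Step 3
Reactants: 2 2-bromo-4-chloro-5-methoxybenzaldehyde; 4 diethyl (4-benzyloxybenzyl)phosphonate
Product: 5 (E)-1-bromo-5-chloro-4-methoxy-2-[2-(4-benzyloxyphenyl)ethenyl]benzene
Conditions: KOt-Bu, THF, 0 °C to rt
Reagents that add atoms: none
Why: Horner–Wadsworth–Emmons olefination of an aryl aldehyde with a benzylphosphonate anion should give the E-stilbene, whose geometry is removed in the next step.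

Step 4
Reactants: 5 (E)-1-bromo-5-chloro-4-methoxy-2-[2-(4-benzyloxyphenyl)ethenyl]benzene
Product: 6 1-bromo-5-chloro-4-methoxy-2-[2-(4-benzyloxyphenyl)ethyl]benzene
Conditions: TsNHNH2, NaOAc, THF/H2O, reflux
Reagents that add atoms: none
Why: Diimide reduction (HN=NH generated from tosylhydrazide) transfers H2 to the stilbene double bond in a concerted way and should leave the C–Br, C–Cl and O-benzyl bonds untouched, which catalytic hydrogenation over palladium would not.

Step 5
Reactants: 6 1-bromo-5-chloro-4-methoxy-2-[2-(4-benzyloxyphenyl)ethyl]benzene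
Product: 7 2-{5-chloro-4-methoxy-2-[2-(4-benzyloxyphenyl)ethyl]phenyl}-4,4,5,5-tetramethyl-1,3,2-dioxaborolane
Conditions: B2pin2, PdCl2(dppf), KOAc, 1,4-dioxane, 90 °C
Reagents that add atoms: bis(pinacolato)diboron, CC1(C)OB(OC1(C)C)B1OC(C)(C)C(C)(C)O1
Why: Miyaura borylation, in which oxidative addition with this catalyst should occur at the C–Br bond only and leave the electron-rich C–Cl bond for the key step.

Step 6
Reactants: 8 4-bromo-3-hydroxybenzaldehyde
Product: 9 2-bromo-5-(1,3-dioxolan-2-yl)phenol
Conditions: ethylene glycol, TsOH·H2O (cat.), toluene, reflux, Dean–Stark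
Reagents that add atoms: ethylene glycol, OCCO
Why: Acid-catalysed acetalization with azeotropic removal of water masks the aldehyde against the amide base of step 8 and leaves the phenol free.

Step 7
Reactants: 7 2-{5-chloro-4-methoxy-2-[2-(4-benzyloxyphenyl)ethyl]phenyl}-4,4,5,5-tetramethyl-1,3,2-dioxaborolane; 9 2-bromo-5-(1,3-dioxolan-2-yl)phenol
Product: 10 2-{5-chloro-4-methoxy-2-[2-(4-benzyloxyphenyl)ethyl]phenyl}-5-(1,3-dioxolan-2-yl)phenol
Conditions: Pd(PPh3)4, K2CO3, 1,4-dioxane/H2O, 90 °C; neutral work-up (aq NH4Cl)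
Reagents that add atoms: none
Why: Suzuki–Miyaura coupling of an unprotected 2-bromophenol with an arylboronate forms the C9a–C9b bond, because the triphenylphosphine catalyst inserts into C–Br and not into the aryl chloride, and the acetal is stable to aqueous base.

Step 8
Reactants: 10 2-{5-chloro-4-methoxy-2-[2-(4-benzyloxyphenyl)ethyl]phenyl}-5-(1,3-dioxolan-2-yl)phenol
Product: 13 1-[2-(4-benzyloxyphenyl)ethyl]-7-(1,3-dioxolan-2-yl)-3-methoxydibenzofuran, via lithium aryne-phenoxide 11 (not isolated), via 4-lithiodibenzofuran 12 (not isolated)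
Conditions: LiTMP (3.5 equiv), THF, −78 °C to 0 °C; then aq NH4Cl
Reagents that add atoms: none
Why: The first equivalent of LiTMP gives the lithium phenoxide and a second removes C4a–H, the only hydrogen ortho to chlorine (the other neighbour, C3, carries OMe), so loss of LiCl on warming can give only the C4≡C4a aryne 11. The phenoxide oxygen on C5a, held three atoms from the aryne carbon, adds in the ring plane to C4a and forms the O–C4a bond and the furan ring; the C4 aryllithium 12, flanked by OMe and the new ring oxygen, is protonated on quench. The closest known reaction type is the benzyne ring closure, in which an aryne generated by an amide base from a meta-halo arene is captured by a tethered oxygen, nitrogen or carbanion nucleophile to give a five-membered ring. The ring closes in a 5-exo mode with respect to the aryne triple bond (only C4a enters the new ring), and no stereocentre is formed. Regioselectivity is needed at two levels and is secured twice: the substitution pattern allows one aryne only, and both the tether length and the inductive effect of the C3 methoxy group (negative charge develops at C4, next to oxygen) send the oxygen to C4a. The hindered amide should not compete for the aryne with the intramolecular phenoxide, and the benzyl ether, dioxolane and methyl ether offer it no reactive site at or below 0 °C.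

Step 9
Reactants: 13 1-[2-(4-benzyloxyphenyl)ethyl]-7-(1,3-dioxolan-2-yl)-3-methoxydibenzofuran
Product: 14 9-[2-(4-benzyloxyphenyl)ethyl]-7-methoxydibenzofuran-3-carbaldehyde (the C7 aldehyde in the numbering used here)
Conditions: 1 M HCl, THF, rt
Reagents that add atoms: water, O
Why: Acid-catalysed hydrolysis of the dioxolane releases the aldehyde, while the benzyl and methyl ethers and the dibenzofuran are inert to dilute acid.

Step 10
Reactants: 15 3-bromo-4-methoxybenzyl bromide
Product: 16 diethyl (3-bromo-4-methoxybenzyl)phosphonate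
Conditions: P(OEt)3 (neat), 120 °C
Reagents that add atoms: triethyl phosphite, CCOP(OCC)OCC
Why: Michaelis–Arbuzov reaction at the benzylic bromide, which leaves the aryl bromide untouched.

Step 11
Reactants: 14 9-[2-(4-benzyloxyphenyl)ethyl]-7-methoxydibenzofuran-3-carbaldehyde; 16 diethyl (3-bromo-4-methoxybenzyl)phosphonate
Product: 17 (E)-1-[2-(4-benzyloxyphenyl)ethyl]-7-[2-(3-bromo-4-methoxyphenyl)ethenyl]-3-methoxydibenzofuran
Conditions: KOt-Bu, THF, 0 °C to rt
Reagents that add atoms: none
Why: Horner–Wadsworth–Emmons olefination attaches ring C to C7 as the E-stilbene, under conditions too mild to affect the aryl bromide.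

Step 12
Reactants: 17 (E)-1-[2-(4-benzyloxyphenyl)ethyl]-7-[2-(3-bromo-4-methoxyphenyl)ethenyl]-3-methoxydibenzofuran
Product: 18 1-[2-(4-benzyloxyphenyl)ethyl]-7-[2-(3-bromo-4-methoxyphenyl)ethyl]-3-methoxydibenzofuran
Conditions: TsNHNH2, NaOAc, THF/H2O, reflux
Reagents that add atoms: none
Why: Diimide reduction saturates the stilbene and keeps the aryl bromide needed for the ring closure as well as the benzyl ether.

Step 13
Reactants: 18 1-[2-(4-benzyloxyphenyl)ethyl]-7-[2-(3-bromo-4-methoxyphenyl)ethyl]-3-methoxydibenzofuran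
Product: 19 4-{2-[7-[2-(3-bromo-4-methoxyphenyl)ethyl]-3-methoxydibenzofuran-1-yl]ethyl}phenol
Conditions: BCl3, pentamethylbenzene, CH2Cl2, −78 °C; then MeOH, H2O
Reagents that add atoms: none
Why: Lewis-acid debenzylation with a non-Lewis-basic cation scavenger cleaves the aryl benzyl ether at low temperature without touching the aryl methyl ethers or the C–Br bond, which hydrogenolysis would endanger.

Step 14
Reactants: 19 4-{2-[7-[2-(3-bromo-4-methoxyphenyl)ethyl]-3-methoxydibenzofuran-1-yl]ethyl}phenol
Product: 20 di-O-methylasterelin A (asterelin A with OMe at C3 of ring A and at C4 of ring C)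
Conditions: CuI, N,N-dimethylglycine hydrochloride, Cs2CO3, 1,4-dioxane, 100 °C, high dilution (about 2 mM, slow addition)
Reagents that add atoms: none
Why: Copper-catalysed Ullmann diaryl ether synthesis, run intramolecularly under high dilution, joins the ring D phenoxide to the ring C carbon bearing bromine and should close the 18-membered ring, the two flexible ethano bridges allowing the ends to meet.

Step 15
Reactants: 20 di-O-methylasterelin A
Product: 21 asterelin A
Conditions: BBr3, CH2Cl2, −78 °C to rt; then H2O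
Reagents that add atoms: none
Why: Boron tribromide demethylation cleaves both aryl methyl ethers, while the diaryl ether and the dibenzofuran C–O bonds are not cleaved under these conditions.

**Compound list**

1 | 4-chloro-3-methoxybenzaldehyde | COc1cc(C=O)ccc1Cl | starting material
2 | 2-bromo-4-chloro-5-methoxybenzaldehyde | COc1cc(C=O)c(Br)cc1Cl | intermediate
3 | 4-benzyloxybenzyl chloride | ClCc1ccc(OCc2ccccc2)cc1 | starting material
4 | diethyl (4-benzyloxybenzyl)phosphonate | CCOP(=O)(Cc1ccc(OCc2ccccc2)cc1)OCC | intermediate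
5 | (E)-1-bromo-5-chloro-4-methoxy-2-[2-(4-benzyloxyphenyl)ethenyl]benzene | COc1cc(/C=C/c2ccc(OCc3ccccc3)cc2)c(Br)cc1Cl | intermediate
6 | 1-bromo-5-chloro-4-methoxy-2-[2-(4-benzyloxyphenyl)ethyl]benzene | COc1cc(CCc2ccc(OCc3ccccc3)cc2)c(Br)cc1Cl | intermediate
7 | 2-{5-chloro-4-methoxy-2-[2-(4-benzyloxyphenyl)ethyl]phenyl}-4,4,5,5-tetramethyl-1,3,2-dioxaborolane | COc1cc(CCc2ccc(OCc3ccccc3)cc2)c(cc1Cl)B1OC(C)(C)C(C)(C)O1 | intermediate
8 | 4-bromo-3-hydroxybenzaldehyde | O=Cc1ccc(Br)c(O)c1 | starting material
9 | 2-bromo-5-(1,3-dioxolan-2-yl)phenol | Oc1cc(ccc1Br)C1OCCO1 | intermediate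
10 | 2-{5-chloro-4-methoxy-2-[2-(4-benzyloxyphenyl)ethyl]phenyl}-5-(1,3-dioxolan-2-yl)phenol (aryne precursor) | COc1cc(CCc2ccc(OCc3ccccc3)cc2)c(cc1Cl)-c1ccc(cc1O)C1OCCO1 | intermediate
11 | lithium aryne-phenoxide: lithium salt of 10 after loss of HCl, C4≡C4a triple bond in ring A | [Li+].COC1=CC(CCc2ccc(OCc3ccccc3)cc2)=C(C#C1)c1ccc(cc1[O-])C1OCCO1 | intermediate (not isolated)
12 | 4-lithiodibenzofuran: 13 with lithium in place of hydrogen at C4 | COc1cc(CCc2ccc(OCc3ccccc3)cc2)c2c(c1[Li])oc1cc(ccc12)C1OCCO1 | intermediate (not isolated)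
13 | 1-[2-(4-benzyloxyphenyl)ethyl]-7-(1,3-dioxolan-2-yl)-3-methoxydibenzofuran | COc1cc(CCc2ccc(OCc3ccccc3)cc2)c2c(c1)oc1cc(ccc12)C1OCCO1 | intermediate
14 | 9-[2-(4-benzyloxyphenyl)ethyl]-7-methoxydibenzofuran-3-carbaldehyde | COc1cc(CCc2ccc(OCc3ccccc3)cc2)c2c(c1)oc1cc(C=O)ccc12 | intermediate
15 | 3-bromo-4-methoxybenzyl bromide | COc1ccc(CBr)cc1Br | starting material
16 | diethyl (3-bromo-4-methoxybenzyl)phosphonate | CCOP(=O)(Cc1ccc(OC)c(Br)c1)OCC | intermediate
17 | (E)-1-[2-(4-benzyloxyphenyl)ethyl]-7-[2-(3-bromo-4-methoxyphenyl)ethenyl]-3-methoxydibenzofuran | COc1cc(CCc2ccc(OCc3ccccc3)cc2)c2c(c1)oc1cc(/C=C/c3ccc(OC)c(Br)c3)ccc12 | intermediate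
18 | 1-[2-(4-benzyloxyphenyl)ethyl]-7-[2-(3-bromo-4-methoxyphenyl)ethyl]-3-methoxydibenzofuran | COc1cc(CCc2ccc(OCc3ccccc3)cc2)c2c(c1)oc1cc(CCc3ccc(OC)c(Br)c3)ccc12 | intermediate
19 | 4-{2-[7-[2-(3-bromo-4-methoxyphenyl)ethyl]-3-methoxydibenzofuran-1-yl]ethyl}phenol | COc1cc(CCc2ccc(O)cc2)c2c(c1)oc1cc(CCc3ccc(OC)c(Br)c3)ccc12 | intermediate
20 | di-O-methylasterelin A | COc1cc2c3c(c1)oc1cc(ccc13)CCc1ccc(OC)c(c1)Oc1ccc(cc1)CC2 | intermediate
21 | asterelin A | Oc1cc2c3c(c1)oc1cc(ccc13)CCc1ccc(O)c(c1)Oc1ccc(cc1)CC2 | target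

**Step count and risks**

Total step count: 15. Longest linear sequence: 12 steps (steps 1, 3, 4, 5, 7, 8, 9, 11, 12, 13, 14, 15).

Steps most likely to fail:

Step 8 (aryne cyclization). Deprotonation of C4a–H, which sits between chlorine and the anionic phenoxide ring, may be slow. The aryne may then be intercepted intermolecularly by amide or by a second phenoxide, or the base may attack the benzylic O–CH2 of the benzyl ether. The fallback sets out from 10 and comes back at 13. The chlorine, which serves only the aryne, is removed by palladium-catalysed hydrodechlorination (PdCl2(dppf), TMEDA, NaBH4, THF) to give 2-{4-methoxy-2-[2-(4-benzyloxyphenyl)ethyl]phenyl}-5-(1,3-dioxolan-2-yl)phenol F1. The O–C4a bond is then formed by the phenol-directed C–H activation/C–O cyclization of 2-arylphenols (Pd(OAc)2, the carbene ligand IPr, sodium 2,4,6-trimethylbenzoate, K2CO3, 4,5-diazafluoren-9-one, air, mesitylene, 120 °C). C4a–H is the only free position ortho to the biaryl bond on ring A, so the closure should deliver 13.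

Step 14 (Ullmann macro-etherification). Oligomerization may outrun ring closure, because copper insertion at the electron-rich bromide ortho to methoxy is slow and the rigid dibenzofuran adds strain to the 18-membered ring. The fallback sets out from 13 and comes back at 20; it forms the diaryl ether first and closes the ring at the C7 ethano bridge.
- Hydrogenolysis (H2, Pd/C, EtOAc) gives 4-{2-[7-(1,3-dioxolan-2-yl)-3-methoxydibenzofuran-1-yl]ethyl}phenol F2.
- Chan–Lam coupling with (5-formyl-2-methoxyphenyl)boronic acid (Cu(OAc)2, pyridine, 4 Å molecular sieves, CH2Cl2, air) gives the diaryl ether aldehyde F3.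
- NaBH4 in MeOH gives the benzylic alcohol F4.
- PPh3·HBr in refluxing MeCN, with cleavage of the acetal by the acid, gives the formyl phosphonium bromide F5.
- Intramolecular Wittig reaction (NaOMe, CH2Cl2, high dilution) gives the macrocyclic stilbene F6 (E/Z mixture expected, geometry left open).
- Hydrogenation (H2, Pd/C) gives 20.

Step 7 (Suzuki coupling). Oxidative addition into the electron-rich bromophenoxide may be sluggish, and the ortho-substituted boronate 7 may protodeboronate in the meantime. The fallback sets out from 9 and 6 and comes back at 10; it reverses the roles of the partners and masks the phenol.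
- Silylation of 9 (TBSCl, imidazole, DMF) gives tert-butyl[2-bromo-5-(1,3-dioxolan-2-yl)phenoxy]dimethylsilane F7.
- Miyaura borylation (B2pin2, PdCl2(dppf), KOAc, dioxane) gives the silyl-protected pinacol boronate F8.
- Suzuki coupling with bromide 6 (Pd(PPh3)4, K2CO3, dioxane/H2O; oxidative addition now at the C–Br bond of 6, the chloride inert) gives the silyl ether of the biaryl F9.
- Bu4NF in THF releases 10.

Further compounds
F1 | step 8 | 2-{4-methoxy-2-[2-(4-benzyloxyphenyl)ethyl]phenyl}-5-(1,3-dioxolan-2-yl)phenol | COc1cc(CCc2ccc(OCc3ccccc3)cc2)c(cc1)-c1ccc(cc1O)C1OCCO1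
F2 | step 14 | 4-{2-[7-(1,3-dioxolan-2-yl)-3-methoxydibenzofuran-1-yl]ethyl}phenol | COc1cc(CCc2ccc(O)cc2)c2c(c1)oc1cc(ccc12)C1OCCO1
F3 | step 14 | 3-(4-{2-[7-(1,3-dioxolan-2-yl)-3-methoxydibenzofuran-1-yl]ethyl}phenoxy)-4-methoxybenzaldehyde | COc1cc(CCc2ccc(Oc3cc(C=O)ccc3OC)cc2)c2c(c1)oc1cc(ccc12)C1OCCO1
F4 | step 14 | [3-(4-{2-[7-(1,3-dioxolan-2-yl)-3-methoxydibenzofuran-1-yl]ethyl}phenoxy)-4-methoxyphenyl]methanol | COc1cc(CCc2ccc(Oc3cc(CO)ccc3OC)cc2)c2c(c1)oc1cc(ccc12)C1OCCO1
F5 | step 14 | {3-[4-(2-{7-formyl-3-methoxydibenzofuran-1-yl}ethyl)phenoxy]-4-methoxybenzyl}triphenylphosphonium bromide | [Br-].COc1cc(CCc2ccc(Oc3cc(C[P+](c4ccccc4)(c4ccccc4)c4ccccc4)ccc3OC)cc2)c2c(c1)oc1cc(C=O)ccc12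
F6 | step 14 | macrocyclic stilbene: 20 with a CH=CH bridge between C7 and ring C (E/Z mixture, geometry left open) | COc1cc2c3c(c1)oc1cc(ccc13)C=Cc1ccc(OC)c(c1)Oc1ccc(cc1)CC2
F7 | step 7 | tert-butyl[2-bromo-5-(1,3-dioxolan-2-yl)phenoxy]dimethylsilane | CC(C)(C)[Si](C)(C)Oc1cc(ccc1Br)C1OCCO1
F8 | step 7 | tert-butyl[5-(1,3-dioxolan-2-yl)-2-(4,4,5,5-tetramethyl-1,3,2-dioxaborolan-2-yl)phenoxy]dimethylsilane | CC(C)(C)[Si](C)(C)Oc1cc(ccc1B1OC(C)(C)C(C)(C)O1)C1OCCO1
F9 | step 7 | tert-butyldimethylsilyl ether of 10 | COc1cc(CCc2ccc(OCc3ccccc3)cc2)c(cc1Cl)-c1ccc(cc1O[Si](C)(C)C(C)(C)C)C1OCCO1
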